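Ring B is built around a ready-made diaryl ether oxygen instead of by coupling two arenes. The arc C3'–C2'–C1'–C6'–C5' of ring B, oxygenated at C2', C1' and C6', is an acetylacetone unit bearing ring A as an aryloxy group on its central carbon. Only C4', the sulfate-bearing carbon at carbonic acid oxidation level, is missing. One operation joins both methyl carbons to the carbon of dimethyl carbonate (C3'–C4', C4'–C5') by two Claisen acylations and aromatises to the 2-aryloxyphloroglucinol. The precursor is a 3-aryloxypentane-2,4-dione whose ring A carries a benzyl ether (future hydroxyl) and a TIPS ether (future sulfate).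

Key step: step 4

Assumption: the target is drawn as the free bis(hydrogen sulfate); because aryl hydrogen sulfates hydrolyse under their own acidity, the sulfated compounds are carried as disodium salts and the acid form is released only in the last operation, cold, by cation exchange.

Step 1
Reactants: 1 phloroglucinol (benzene-1,3,5-triol)
Product: 2 5-(benzyloxy)benzene-1,3-diol
Conditions: 1 (3 equiv, anhydrous), BnBr (1 equiv), K2CO3 (1.1 equiv), DMF, 0 °C → rt
Reagents that add atoms: benzyl bromide, BrCc1ccccc1
Why: Williamson O-benzylation in which a threefold excess of the cheap, water-soluble triol and only one equivalent of weak base should hold the reaction at the mono-ether and limit C-benzylation, the surplus 1 being washed out with water.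

Step 2
Reactants: 2 5-(benzyloxy)benzene-1,3-diol
Product: 3 3-(benzyloxy)-5-(triisopropylsilyloxy)phenol
Conditions: TIPSCl (1.0 equiv), imidazole (2.2 equiv), DMF, 0 °C → rt
Reagents that add atoms: chlorotriisopropylsilane, CC(C)[Si](Cl)(C(C)C)C(C)C
Why: Imidazole-promoted silylation of one of two equivalent phenols (statistical desymmetrisation with recyclable diol and bis-silyl ether); TIPS is chosen because it is the aryl silyl ether best able to withstand the lithium amide and LiOMe of step 4.

Step 3
Reactants: 3 3-(benzyloxy)-5-(triisopropylsilyloxy)phenol; 4 3-chloropentane-2,4-dione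
Product: 5 3-[3-(benzyloxy)-5-(triisopropylsilyloxy)phenoxy]pentane-2,4-dione
Conditions: K2CO3 (2.2 equiv), acetone, reflux; pH 5 buffer work-up
Reagents that add atoms: none
Why: SN2 O-alkylation of a phenoxide by an α-chloro-β-diketone, an established entry to 3-aryloxypentane-2,4-diones; anhydrous carbonate spares both ethers, the product rests as its enolate (shielded from retro-Claisen deacetylation), and the buffered work-up avoids acid-induced cyclodehydration to a benzofuran.

Step 4
Reactants: 5 3-[3-(benzyloxy)-5-(triisopropylsilyloxy)phenoxy]pentane-2,4-dione; 6 dimethyl carbonate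
Product: 8 2-[3-(benzyloxy)-5-(triisopropylsilyloxy)phenoxy]benzene-1,3,5-triol, via methyl 4-aryloxy-3,5-dioxohexanoate 7 (not isolated)
Conditions: LiN(i-Pr)2 (commercial solution, 3.3 equiv), THF, −78 → 0 °C; 6 (1.05 equiv), −78 → 0 °C; LiN(i-Pr)2 (2.5 equiv), 0 → 40 °C; 1 M HCl, 0 °C, under Ar
Reagents that add atoms: none
Why: Proposed new method: LiN(i-Pr)2 first removes the C1' proton and one methyl proton of 5, and the terminal carbanion of this dianion, its most basic and least delocalised site, attacks 6 to make the C3'–C4' bond and give keto ester 7, which spare base stores at once as its enolate. The second portion of base deprotonates the remaining methyl group, and C5' then adds to the ester carbonyl in a 6-(enolendo)-exo-trig Claisen (Dieckmann-type) closure that makes the C4'–C5' bond; i-Pr2NH in the flask can shuttle protons so that the tautomeric polyanion with a non-enolised, still electrophilic ester is accessible, and loss of methoxide followed by enolisation to the aromatic trilithium phenolate is an irreversible sink. The closest known reaction types are the terminal methoxycarbonylation of 1,3-diketone dianions by dialkyl carbonates and the base-driven Claisen cyclisation of 3,5-dioxohexanoates to phloroglucinols; what is untested is their union in one flask on a diketone with a central aryloxy group. No stereocentre is formed, since the labile C4 of 7 ends as the sp2 carbon C1'. The selectivity needed is acylation at a methyl carbon and closure through carbon instead of oxygen (arene, not 4-hydroxy-2-pyrone): the fully substituted, strongly delocalised C1' enolate is the poorer nucleophile, a carbanionic C5' outruns the enolate oxygen, and any pyrone can be reopened by the LiOMe present while the phenolate cannot revert. The aryloxy group itself helps, because allylic 1,3-strain with both chain ends disfavours the extended O,O-chelated diketonate, its oxygen can share lithium with the C2' and C6' oxygens in the folded rotamer that brings C5' next to C4', and, bound to an enolate sp2 carbon, it has no pathway for expulsion.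

Step 5
Reactants: 8 2-[3-(benzyloxy)-5-(triisopropylsilyloxy)phenoxy]benzene-1,3,5-triol
Product: 9 2-[3-(benzyloxy)-5-(triisopropylsilyloxy)phenoxy]-5-(triisopropylsilyloxy)benzene-1,3-diol
Conditions: TIPSCl (1.0 equiv, slow addition), imidazole (2.5 equiv), CH2Cl2/DMF, −20 → 0 °C
Reagents that add atoms: chlorotriisopropylsilane, CC(C)[Si](Cl)(C(C)C)C(C)C
Why: Sterically governed phenol silylation, in which the C4' hydroxyl has two ortho hydrogens while the C2' and C6' hydroxyls each sit beside the twisted aryloxy group, so the bulky silyl chloride should take the open site.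

Step 6
Reactants: 9 2-[3-(benzyloxy)-5-(triisopropylsilyloxy)phenoxy]-5-(triisopropylsilyloxy)benzene-1,3-diol
Product: 10 1,3-bis(benzyloxy)-2-[3-(benzyloxy)-5-(triisopropylsilyloxy)phenoxy]-5-(triisopropylsilyloxy)benzene
Conditions: BnBr (2.6 equiv), K2CO3 (3 equiv), acetone, reflux
Reagents that add atoms: benzyl bromide, BrCc1ccccc1
Why: Williamson O-benzylation of the two remaining phenols under anhydrous carbonate conditions that aryl TIPS ethers tolerate, with C3' and C5' shielded by the neighbouring silyl ether so that C-benzylation should stay minor.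

Step 7
Reactants: 10 1,3-bis(benzyloxy)-2-[3-(benzyloxy)-5-(triisopropylsilyloxy)phenoxy]-5-(triisopropylsilyloxy)benzene
Product: 11 3,5-bis(benzyloxy)-4-[3-(benzyloxy)-5-hydroxyphenoxy]phenol
Conditions: Bu4NF (2.2 equiv), AcOH (2.2 equiv), THF, 0 °C
Reagents that add atoms: none
Why: Fluoride-induced cleavage of both aryl silyl ethers in one operation, buffered with acetic acid so that the electron-rich phenoxides are protonated at once, while benzyl ethers are inert.

Step 8
Reactants: 11 3,5-bis(benzyloxy)-4-[3-(benzyloxy)-5-hydroxyphenoxy]phenol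
Product: 12 disodium 3,5-bis(benzyloxy)-4-[3-(benzyloxy)-5-(sulfonatooxy)phenoxy]phenyl sulfate
Conditions: SO3·pyridine (6 equiv), pyridine, rt; 1 M NaOH to pH 8, 0 °C; reversed-phase chromatography
Reagents that add atoms: sulfur trioxide–pyridine complex, [O-]S(=O)(=O)[n+]1ccccc1; sodium hydroxide, [Na+].[OH-]
Why: Phenol O-sulfation with an SO3–amine complex, whose sites are fixed by the protecting-group pattern because only the ring A and the C4' hydroxyls are free, and the basic work-up gives base-stable sodium salts.

Step 9
Reactants: 12 disodium 3,5-bis(benzyloxy)-4-[3-(benzyloxy)-5-(sulfonatooxy)phenoxy]phenyl sulfate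
Product: 14 3,5-dihydroxy-4-[3-hydroxy-5-(sulfooxy)phenoxy]phenyl hydrogen sulfate (target), via target disodium salt 13 (not isolated)
Conditions: H2 (1 atm), Pd/C, MeOH/H2O, rt; filter; sulfonic acid cation-exchange resin (H+ form), H2O, 0–5 °C; freeze-dry
Reagents that add atoms: none
Why: Catalytic hydrogenolysis of the three aryl benzyl ethers under neutral conditions that aryl sulfate salts tolerate, followed by sodium-for-proton cation exchange in cold water to release the acid form without a mineral acid.

Compound list
1 | phloroglucinol (benzene-1,3,5-triol) | Oc1cc(O)cc(O)c1 | starting material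
2 | 5-(benzyloxy)benzene-1,3-diol | Oc1cc(O)cc(OCc2ccccc2)c1 | intermediate
3 | 3-(benzyloxy)-5-(triisopropylsilyloxy)phenol | Oc1cc(OCc2ccccc2)cc(O[Si](C(C)C)(C(C)C)C(C)C)c1 | intermediate
4 | 3-chloropentane-2,4-dione | CC(=O)C(Cl)C(C)=O | starting material
5 | 3-[3-(benzyloxy)-5-(triisopropylsilyloxy)phenoxy]pentane-2,4-dione | CC(=O)C(Oc1cc(OCc2ccccc2)cc(O[Si](C(C)C)(C(C)C)C(C)C)c1)C(C)=O | intermediate
6 | dimethyl carbonate | COC(=O)OC | starting material
7 | methyl 4-[3-(benzyloxy)-5-(triisopropylsilyloxy)phenoxy]-3,5-dioxohexanoate (not isolated; C4 enolisable, no defined configuration) | COC(=O)CC(=O)C(Oc1cc(OCc2ccccc2)cc(O[Si](C(C)C)(C(C)C)C(C)C)c1)C(C)=O | intermediate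
8 | 2-[3-(benzyloxy)-5-(triisopropylsilyloxy)phenoxy]benzene-1,3,5-triol | Oc1cc(O)c(Oc2cc(OCc3ccccc3)cc(O[Si](C(C)C)(C(C)C)C(C)C)c2)c(O)c1 | intermediate
9 | 2-[3-(benzyloxy)-5-(triisopropylsilyloxy)phenoxy]-5-(triisopropylsilyloxy)benzene-1,3-diol | Oc1cc(O[Si](C(C)C)(C(C)C)C(C)C)cc(O)c1Oc1cc(OCc2ccccc2)cc(O[Si](C(C)C)(C(C)C)C(C)C)c1 | intermediate
10 | 1,3-bis(benzyloxy)-2-[3-(benzyloxy)-5-(triisopropylsilyloxy)phenoxy]-5-(triisopropylsilyloxy)benzene | CC(C)[Si](Oc1cc(OCc2ccccc2)c(Oc2cc(OCc3ccccc3)cc(O[Si](C(C)C)(C(C)C)C(C)C)c2)c(OCc2ccccc2)c1)(C(C)C)C(C)C | intermediate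
11 | 3,5-bis(benzyloxy)-4-[3-(benzyloxy)-5-hydroxyphenoxy]phenol | Oc1cc(OCc2ccccc2)c(Oc2cc(O)cc(OCc3ccccc3)c2)c(OCc2ccccc2)c1 | intermediate
12 | disodium 3,5-bis(benzyloxy)-4-[3-(benzyloxy)-5-(sulfonatooxy)phenoxy]phenyl sulfate | [Na+].[Na+].[O-]S(=O)(=O)Oc1cc(OCc2ccccc2)c(Oc2cc(OCc3ccccc3)cc(OS(=O)(=O)[O-])c2)c(OCc2ccccc2)c1 | intermediate
13 | disodium 3,5-dihydroxy-4-[3-hydroxy-5-(sulfonatooxy)phenoxy]phenyl sulfate (not isolated) | [Na+].[Na+].[O-]S(=O)(=O)Oc1cc(O)cc(Oc2c(O)cc(OS(=O)(=O)[O-])cc2O)c1 | intermediate
14 | 3,5-dihydroxy-4-[3-hydroxy-5-(sulfooxy)phenoxy]phenyl hydrogen sulfate (CNP0460023.0; achiral, no stereocentres) | O=S(=O)(O)Oc1cc(O)cc(Oc2c(O)cc(OS(=O)(=O)O)cc2O)c1 | target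

Total step count: 9. Longest linear sequence: 9 steps (1 → 14).

Steps most likely to fail

Step 4. The sequence may stall after the first acylation because the enolised keto ester is a weak electrophile. Closure may also run through oxygen, the amide base may consume the carbonate, or prolonged warming may strip the ring A silyl group. The fallback sets out from 1 and 3, comes back at 8, and gives up the benzannulation for a classical ether coupling. Phloroglucinol 1 would be converted with MOMCl and i-Pr2NEt (CH2Cl2) into 1,3,5-tris(methoxymethoxy)benzene F1. This would be lithiated between two acetal oxygens (n-BuLi, THF, 0 °C) and quenched with I2 to give 2-iodo-1,3,5-tris(methoxymethoxy)benzene F2. Ullmann ether coupling of the iodide with phenol 3 (CuI, N,N-dimethylglycine, Cs2CO3, dioxane, 90 °C) would give {3-(benzyloxy)-5-[2,4,6-tris(methoxymethoxy)phenoxy]phenoxy}triisopropylsilane F3. Mild acid methanolysis (HCl, MeOH/THF, 40 °C), which spares the benzyl and the aryl TIPS ether, would then return triol 8.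

Step 5. Discrimination between the C4' hydroxyl and the two hydroxyls beside the ether oxygen may be poor, or silylation may run on to bis-ethers. The fallback sets out from 8, comes back at 9, and moves the selection from a kinetic protection to an enzymatic deprotection. Triol 8 would be peracetylated (Ac2O, pyridine) to 2-[3-(benzyloxy)-5-(triisopropylsilyloxy)phenoxy]benzene-1,3,5-triyl triacetate F4. Lipase-catalysed butanolysis (Candida antarctica lipase B, n-BuOH, MTBE, 40 °C) is a known way of removing the least hindered acetate from polyphenol peracetates. It would free only the C4' oxygen and give 2-[3-(benzyloxy)-5-(triisopropylsilyloxy)phenoxy]-5-hydroxy-1,3-phenylene diacetate F5. Silylation with TIPSOTf and 2,6-lutidine (CH2Cl2, 0 °C) would give 2-[3-(benzyloxy)-5-(triisopropylsilyloxy)phenoxy]-5-(triisopropylsilyloxy)-1,3-phenylene diacetate F6. Hydrazinolysis of the two aryl acetates (N2H4·H2O, THF, 0 °C) would then deliver 9.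

Step 8. The double sulfation may stay incomplete, and sulfate may be lost while the amphiphilic mono- and bis-sulfate salts are separated. The fallback sets out from 11, comes back at 14, and uses masked, neutral sulfate diesters. Bis-phenol 11 would react with 2,2,2-trichloroethyl chlorosulfate (Et3N, DMAP, THF, 0 °C → rt). This would give 3,5-bis(benzyloxy)-4-{3-(benzyloxy)-5-[(2,2,2-trichloroethoxy)sulfonyloxy]phenoxy}phenyl 2,2,2-trichloroethyl sulfate F7, which can be purified on silica. Pd/C with HCO2NH4 in MeOH would then remove both trichloroethyl groups and all three benzyl ethers in one buffered reductive operation. The product would be diammonium 3,5-dihydroxy-4-[3-hydroxy-5-(sulfonatooxy)phenoxy]phenyl sulfate F8, which the cold cation exchange of step 9 would convert into 14.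

Further compounds
F1 | step 4 | 1,3,5-tris(methoxymethoxy)benzene | COCOc1cc(OCOC)cc(OCOC)c1
F2 | step 4 | 2-iodo-1,3,5-tris(methoxymethoxy)benzene | COCOc1cc(OCOC)c(I)c(OCOC)c1
F3 | step 4 | {3-(benzyloxy)-5-[2,4,6-tris(methoxymethoxy)phenoxy]phenoxy}triisopropylsilane | COCOc1cc(OCOC)c(Oc2cc(OCc3ccccc3)cc(O[Si](C(C)C)(C(C)C)C(C)C)c2)c(OCOC)c1
F4 | step 5 | 2-[3-(benzyloxy)-5-(triisopropylsilyloxy)phenoxy]benzene-1,3,5-triyl triacetate | CC(=O)Oc1cc(OC(C)=O)c(Oc2cc(OCc3ccccc3)cc(O[Si](C(C)C)(C(C)C)C(C)C)c2)c(OC(C)=O)c1
F5 | step 5 | 2-[3-(benzyloxy)-5-(triisopropylsilyloxy)phenoxy]-5-hydroxy-1,3-phenylene diacetate | CC(=O)Oc1cc(O)cc(OC(C)=O)c1Oc1cc(OCc2ccccc2)cc(O[Si](C(C)C)(C(C)C)C(C)C)c1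
F6 | step 5 | 2-[3-(benzyloxy)-5-(triisopropylsilyloxy)phenoxy]-5-(triisopropylsilyloxy)-1,3-phenylene diacetate | CC(=O)Oc1cc(O[Si](C(C)C)(C(C)C)C(C)C)cc(OC(C)=O)c1Oc1cc(OCc2ccccc2)cc(O[Si](C(C)C)(C(C)C)C(C)C)c1
F7 | step 8 | 3,5-bis(benzyloxy)-4-{3-(benzyloxy)-5-[(2,2,2-trichloroethoxy)sulfonyloxy]phenoxy}phenyl 2,2,2-trichloroethyl sulfate | ClC(Cl)(Cl)COS(=O)(=O)Oc1cc(OCc2ccccc2)c(Oc2cc(OCc3ccccc3)cc(OS(=O)(=O)OCC(Cl)(Cl)Cl)c2)c(OCc2ccccc2)c1
F8 | step 8 | diammonium 3,5-dihydroxy-4-[3-hydroxy-5-(sulfonatooxy)phenoxy]phenyl sulfate | [NH4+].[NH4+].[O-]S(=O)(=O)Oc1cc(O)cc(Oc2c(O)cc(OS(=O)(=O)[O-])cc2O)c1
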